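Assumption: (S)-(+)-linalool (coriandrol) of high enantiomeric purity, pent-1-en-4-yne and 3-[(tert-butyldimethylsilyl)oxy]propanal are bought; positions C1–C20 use cembrane numbering (C1 = ring-fusion CH bearing C15, lactone O on C2, C16 = lactone C=O, C17 = exocyclic CH2).

**Retrosynthetic overview**
1. Target ⇐ hydroxyl-directed epoxidation of the 11Z olefin from the C13 carbinol of a macrocyclic diol (two C–O bonds, sets C11 and C12), then O-acetylation in the same flask.
2. 14-membered carbocycle ⇐ ring-closing metathesis at C6=C7 of an acyclic tetraene.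
3. C12–C13 ⇐ asymmetric Ni/Cr coupling of a (Z)-vinyl iodide, made from (S)-linalool (C8 from the chiral pool), with a cis-lactone aldehyde.
4. cis-α-Methylene-γ-butyrolactone ⇐ asymmetric chromium-catalysed 2-(alkoxycarbonyl)allylation/lactonisation of (2E)-3-methylhexa-2,5-dienal with a Morita–Baylis–Hillman-derived allylic bromide.
5. Ring order: ring B (lactone) first, ring A (14-membered carbocycle) second, ring C (oxirane) last.

**Route**

Step 1
Reactants: 1 (S)-(+)-linalool [(3S)-3,7-dimethylocta-1,6-dien-3-ol]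
Product: 3 (5S)-5-ethenyl-5-methyloxolan-2-ol, via ozonide 2 (not isolated)
Conditions: O3 (1.0 equiv), CH2Cl2, −78 °C; Me2S, −78 °C → rt
Reagents that add atoms: ozone, [O-][O+]=O
Why: Ozonolysis cleaves the electron-rich trisubstituted olefin much faster than the vinyl group, the γ-hydroxy aldehyde closes to the lactol, and the C8 carbinol (S) is carried over from 1 untouched.

Step 2
Reactants: 3 (5S)-5-ethenyl-5-methyloxolan-2-ol
Product: 4 (3S,6Z)-7-iodo-3-methylocta-1,6-dien-3-ol
Conditions: [Ph3PCH2CH3]I (2.5 equiv), n-BuLi, THF, 0 °C → rt; I2, −78 °C; NaN(SiMe3)2, −20 °C; then 3, −78 → −20 °C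
Reagents that add atoms: ethyltriphenylphosphonium iodide, CC[P+](c1ccccc1)(c1ccccc1)c1ccccc1.[I-]; iodine, II
Why: Stork–Zhao α-iodo Wittig olefination of the open hydroxy-aldehyde form of the lactol proceeds under kinetic control to the (Z)-2-iodoalkene (iodine cis to the chain); no stereocentre is formed or touched.

Step 3
Reactants: 5 3-[(tert-butyldimethylsilyl)oxy]propanal; 6 methyl acrylate
Product: 7 methyl 5-[(tert-butyldimethylsilyl)oxy]-3-hydroxy-2-methylidenepentanoate (racemic)
Conditions: DABCO (1.0 equiv), 6 (3 equiv), MeOH, rt, 72 h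
Reagents that add atoms: none
Why: Morita–Baylis–Hillman reaction; the new carbinol centre forms racemic and is erased in step 4.

Step 4
Reactants: 7 methyl 5-[(tert-butyldimethylsilyl)oxy]-3-hydroxy-2-methylidenepentanoate
Product: 8 methyl (2Z)-2-(bromomethyl)-5-[(tert-butyldimethylsilyl)oxy]pent-2-enoate
Conditions: NBS (1.2 equiv), Me2S (1.4 equiv), CH2Cl2, 0 °C → rt
Reagents that add atoms: N-bromosuccinimide, O=C1CCC(=O)N1Br
Why: Corey–Kim-type activation of the allylic alcohol and SN2′ attack of bromide at the methylene carbon give the conjugated enoate with the chain trans to the ester (2Z), leaving the silyl ether intact.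

Step 5
Reactants: 9 pent-1-en-4-yne
Product: 12 (2E)-3-methylhexa-2,5-dien-1-ol, via alkenylalane 10 (not isolated), via lithium alanate 11 (not isolated)
Conditions: Me3Al (2.0 equiv), Cp2ZrCl2 (0.2 equiv), CH2Cl2, 0 °C → rt; n-BuLi, THF, −78 °C; (CH2O)n, −78 °C → rt; H2O
Reagents that add atoms: trimethylaluminium, C[Al](C)C; paraformaldehyde (formaldehyde unit), C=O
Why: Negishi zirconium-catalysed carboalumination adds Me–Al syn across the terminal alkyne (Al on the terminal carbon), fixing the E trisubstituted olefin, and the alanate is hydroxymethylated with retention.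

Step 6
Reactants: 12 (2E)-3-methylhexa-2,5-dien-1-ol
Product: 13 (2E)-3-methylhexa-2,5-dienal
Conditions: MnO2 (15 equiv), CH2Cl2, rt
Reagents that add atoms: none
Why: Neutral allylic alcohol oxidation with MnO2 leaves the skipped diene unconjugated and the 2E geometry intact.

Step 7
Reactants: 8 methyl (2Z)-2-(bromomethyl)-5-[(tert-butyldimethylsilyl)oxy]pent-2-enoate; 13 (2E)-3-methylhexa-2,5-dienal
Product: 16 (4S,5S)-4-(2-hydroxyethyl)-3-methylidene-5-[(1E)-2-methylpenta-1,4-dien-1-yl]oxolan-2-one, via silyl ether 14 (not isolated), via silyl lactone 15 (not isolated)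
Conditions: CrCl2 (10 mol %), chiral carbazole-bis(oxazoline) ligand (12 mol %, antipode giving the 2S carbinol), Mn (2 equiv), Me3SiCl (1.5 equiv), Et3N (20 mol %), THF, rt; then HF·pyridine, pyridine, THF, 0 °C → rt
Reagents that add atoms: none
Why: Catalytic asymmetric Nozaki–Hiyama 2-(alkoxycarbonyl)allylation: the allylchromium equilibrates to the isomer with the chain cis to CH2–Cr and adds 1,2 to the enal through a chair transition state to give the syn adduct (C1/C2 cis), the ligand on chromium choosing the aldehyde face (C2 S, hence C1 S); HF then removes the trimethylsilyl group, the γ-hydroxy ester closes to the five-membered lactone (ring B) before the primary silyl ether is cleaved.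

Step 8
Reactants: 16 (4S,5S)-4-(2-hydroxyethyl)-3-methylidene-5-[(1E)-2-methylpenta-1,4-dien-1-yl]oxolan-2-one
Product: 17 2-[(2S,3S)-4-methylidene-2-[(1E)-2-methylpenta-1,4-dien-1-yl]-5-oxooxolan-3-yl]acetaldehyde
Conditions: Dess–Martin periodinane (1.3 equiv), pyridine, CH2Cl2, 0 °C → rt
Reagents that add atoms: none
Why: Dess–Martin oxidation of the primary alcohol under buffered conditions; C1 is not α to the new carbonyl, so no stereocentre can epimerise.

Step 9
Reactants: 4 (3S,6Z)-7-iodo-3-methylocta-1,6-dien-3-ol; 17 2-[(2S,3S)-4-methylidene-2-[(1E)-2-methylpenta-1,4-dien-1-yl]-5-oxooxolan-3-yl]acetaldehyde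
Product: 18 (4S,5S)-4-[(2R,3Z,7S)-2,7-dihydroxy-3,7-dimethylnona-3,8-dien-1-yl]-3-methylidene-5-[(1E)-2-methylpenta-1,4-dien-1-yl]oxolan-2-one
Conditions: CrCl2 (4 equiv), chiral oxazoline–sulfonamide ligand (4.4 equiv, antipode giving 13R), Et3N (4.4 equiv), NiCl2 (0.1 equiv), THF, rt; H2O
Reagents that add atoms: none
Why: Nozaki–Hiyama–Kishi coupling: zerovalent nickel inserts into the C–I bond with retention of the Z geometry, the alkenyl group passes to trivalent chromium, and the sulfonamide-ligated alkenylchromium adds to the aldehyde under ligand control to set C13 (R), the remote C1 centre having little say.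

Step 10
Reactants: 18 (4S,5S)-4-[(2R,3Z,7S)-2,7-dihydroxy-3,7-dimethylnona-3,8-dien-1-yl]-3-methylidene-5-[(1E)-2-methylpenta-1,4-dien-1-yl]oxolan-2-one
Product: 19 (1S,2S,3E,6E,8S,11Z,13R)-8,13-dihydroxycembra-3,6,11,15(17)-tetraen-16,2-olide
Conditions: second-generation Grubbs catalyst RuCl2(=CHPh)(PCy3)(H2IMes) (10 mol %), 1,4-benzoquinone (20 mol %), CH2Cl2 (1 mM), 40 °C
Reagents that add atoms: none
Why: Ring-closing metathesis joins only the two monosubstituted olefins (the trisubstituted olefins and the electron-poor exocyclic methylene are inert) to close ring A, the E olefin being favoured because a Z olefin next to the quaternary C8 carbinol is strained; benzoquinone suppresses migration of the skipped diene.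

Step 11
Reactants: 19 (1S,2S,3E,6E,8S,11Z,13R)-8,13-dihydroxycembra-3,6,11,15(17)-tetraen-16,2-olide
Product: 21 (1S,2S,3E,6E,8S,11S,12S,13R)-13-acetoxy-11,12-epoxy-8-hydroxycembra-3,6,15(17)-trien-16,2-olide, via epoxy diol 20 (not isolated)
Conditions: VO(OiPr)3 (5 mol %), bis(hydroxamic acid) L (6 mol %), t-BuOOH (1.3 equiv, decane), toluene, 0 °C; Me2S (0.5 equiv); then Ac2O (1.5 equiv), Et3N, DMAP (10 mol %), 0 °C → rt; L = N,N′-(ethane-1,2-diyl)bis(N-hydroxy-2,2-diphenylacetamide)
Reagents that add atoms: tert-butyl hydroperoxide, CC(C)(C)OO; acetic anhydride, CC(=O)OC(C)=O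
Why: Proposed new method: an achiral 1:1 oxovanadium–bis(hydroxamate) catalyst is used for hydroxyl-directed epoxidation of a Z-trisubstituted secondary allylic alcohol inside a 14-membered polyene that also carries a free tertiary alcohol, with acetylation of the product in the same flask; mechanistically, the chelating bis(hydroxamate) leaves one alkoxide site and one η2-peroxide site on pentavalent vanadium, so only the secondary C13–OH (not the hindered C8–OH) binds, the O–C13–C12=C11 dihedral of about 45° in the oxygen-transfer transition state puts H13 beside the C12 methyl (minimal A(1,2) strain) and C14, already perpendicular to the olefin plane in the ring, on the far face, so oxygen is delivered erythro to the 13R carbinol to give the (11S,12S) oxirane of 21 (ring C), while the weakly Lewis-acidic ligated metal does not trigger transannular opening of the oxirane by the C8 hydroxyl and acetylation with retention caps C13; the closest known reaction type is the Sharpless–Michaelson VO(acac)2/t-BuOOH epoxidation of allylic alcohols and the vanadium–chiral bis(hydroxamic acid) epoxidation of Z-allylic alcohols.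

**Compound list**

1 | (S)-(+)-linalool, (3S)-3,7-dimethylocta-1,6-dien-3-ol | C=C[C@@](C)(O)CCC=C(C)C | starting material
2 | (3S)-5-(5,5-dimethyl-1,2,4-trioxolan-3-yl)-3-methylpent-1-en-3-ol (ozonide) | C=C[C@@](C)(O)CCC1OOC(C)(C)O1 | intermediate (not isolated)
3 | (5S)-5-ethenyl-5-methyloxolan-2-ol (lactol, anomer mixture) | C=C[C@@]1(C)OC(O)CC1 | intermediate
4 | (3S,6Z)-7-iodo-3-methylocta-1,6-dien-3-ol | C=C[C@@](C)(O)CC/C=C(/C)I | intermediate
5 | 3-[(tert-butyldimethylsilyl)oxy]propanal | O=CCCO[Si](C)(C)C(C)(C)C | starting material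
6 | methyl acrylate | C=CC(=O)OC | starting material
7 | methyl 5-[(tert-butyldimethylsilyl)oxy]-3-hydroxy-2-methylidenepentanoate (racemic) | COC(=O)C(=C)C(O)CCO[Si](C)(C)C(C)(C)C | intermediate
8 | methyl (2Z)-2-(bromomethyl)-5-[(tert-butyldimethylsilyl)oxy]pent-2-enoate | COC(=O)/C(CBr)=C/CCO[Si](C)(C)C(C)(C)C | intermediate
9 | pent-1-en-4-yne | C#CCC=C | starting material
10 | dimethyl[(1E)-2-methylpenta-1,4-dien-1-yl]alane | C[Al](C)/C=C(\C)CC=C | intermediate (not isolated)
11 | lithium butyl(dimethyl)[(1E)-2-methylpenta-1,4-dien-1-yl]alanate | [Li+].CCCC[Al-](C)(C)/C=C(\C)CC=C | intermediate (not isolated)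
12 | (2E)-3-methylhexa-2,5-dien-1-ol | OC/C=C(\C)CC=C | intermediate
13 | (2E)-3-methylhexa-2,5-dienal | O=C/C=C(\C)CC=C | intermediate
14 | methyl (3S,4S,5E)-3-{2-[(tert-butyldimethylsilyl)oxy]ethyl}-6-methyl-2-methylidene-4-[(trimethylsilyl)oxy]nona-5,8-dienoate | COC(=O)C(=C)[C@H](CCO[Si](C)(C)C(C)(C)C)[C@@H](O[Si](C)(C)C)/C=C(\C)CC=C | intermediate (not isolated)
15 | (4S,5S)-4-{2-[(tert-butyldimethylsilyl)oxy]ethyl}-3-methylidene-5-[(1E)-2-methylpenta-1,4-dien-1-yl]oxolan-2-one | C=C1C(=O)O[C@@H](/C=C(\C)CC=C)[C@H]1CCO[Si](C)(C)C(C)(C)C | intermediate (not isolated)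
16 | (4S,5S)-4-(2-hydroxyethyl)-3-methylidene-5-[(1E)-2-methylpenta-1,4-dien-1-yl]oxolan-2-one | C=C1C(=O)O[C@@H](/C=C(\C)CC=C)[C@H]1CCO | intermediate
17 | 2-[(2S,3S)-4-methylidene-2-[(1E)-2-methylpenta-1,4-dien-1-yl]-5-oxooxolan-3-yl]acetaldehyde | C=C1C(=O)O[C@@H](/C=C(\C)CC=C)[C@H]1CC=O | intermediate
18 | (4S,5S)-4-[(2R,3Z,7S)-2,7-dihydroxy-3,7-dimethylnona-3,8-dien-1-yl]-3-methylidene-5-[(1E)-2-methylpenta-1,4-dien-1-yl]oxolan-2-one | C=C[C@@](C)(O)CC/C=C(/C)[C@H](O)C[C@@H]1[C@H](/C=C(\C)CC=C)OC(=O)C1=C | intermediate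
19 | (1S,2S,3E,6E,8S,11Z,13R)-8,13-dihydroxycembra-3,6,11,15(17)-tetraen-16,2-olide (14-membered carbocycle cis-fused at C1/C2 to the α-methylene-γ-butyrolactone) | C=C1C(=O)O[C@H]2/C=C(\C)C/C=C/[C@@](C)(O)CC/C=C(/C)[C@H](O)C[C@@H]12 | intermediate
20 | (1S,2S,3E,6E,8S,11S,12R,13R)-11,12-epoxy-8,13-dihydroxycembra-3,6,15(17)-trien-16,2-olide (same oxirane geometry as 21; the C12 label differs only through the priority order) | C=C1C(=O)O[C@H]2/C=C(\C)C/C=C/[C@@](C)(O)CC[C@@H]3O[C@]3(C)[C@H](O)C[C@@H]12 | intermediate (not isolated)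
21 | (1S,2S,3E,6E,8S,11S,12S,13R)-13-acetoxy-11,12-epoxy-8-hydroxycembra-3,6,15(17)-trien-16,2-olide (CNP0288879.2) | C=C1C(=O)O[C@H]2/C=C(\C)C/C=C/[C@@](C)(O)CC[C@@H]3O[C@]3(C)[C@H](OC(C)=O)C[C@@H]12 | target

**Step count**

Total: 11 steps. Longest linear sequence: 7 steps (3, 4, 7, 8, 9, 10, 11) from 5 and 6; steps 1–2 and 5–6 are side branches.

**Three steps most likely to fail**

Step 7 (enantioselectivity and syn/anti ratio of the chromium allylation with a γ-substituted bromide and an enal). The fallback sets out from 7 and 13 and replaces the chromium reagent by a stereospecific closed boron transition state. Acetylation of 7 (Ac2O, DMAP, CH2Cl2) gives methyl 3-(acetyloxy)-5-[(tert-butyldimethylsilyl)oxy]-2-methylidenepentanoate F1. Copper-catalysed SN2′ borylation (CuCl, KOAc, B2pin2, DMF) gives methyl (2E)-5-[(tert-butyldimethylsilyl)oxy]-2-[(4,4,5,5-tetramethyl-1,3,2-dioxaborolan-2-yl)methyl]pent-2-enoate F2, in which the chain is cis to CH2–B. Allylboration of 13 catalysed by a chiral BINOL-derived phosphoric acid (TRIP, the antipode giving 2S; toluene, −30 °C → rt) then gives, through the chair transition state, the syn adduct methyl (3S,4S,5E)-3-{2-[(tert-butyldimethylsilyl)oxy]ethyl}-4-hydroxy-6-methyl-2-methylidenenona-5,8-dienoate F3. HF·pyridine lactonises and desilylates F3, and the route is rejoined at 16.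

Step 10 (macrocyclic ring-closing metathesis: E/Z ratio, oligomers, diene migration). The fallback sets out from 4 and 17 and closes the ring at C12–C13 instead of C6=C7. Cross-metathesis (second-generation Hoveyda–Grubbs catalyst RuCl2(=CH-C6H4-2-OiPr)(H2IMes), excess 4, CH2Cl2, 40 °C) gives the E seco iodo-aldehyde 2-[(2S,3S)-2-[(1E,4E,6S,9Z)-6-hydroxy-10-iodo-2,6-dimethylundeca-1,4,9-trien-1-yl]-4-methylidene-5-oxooxolan-3-yl]acetaldehyde F4. An intramolecular Ni/Cr coupling (CrCl2, NiCl2 cat., the sulfonamide ligand of step 9, Et3N, THF, 2 mM) then forms the C12–C13 bond and the 13R carbinol, and the route is rejoined at 19.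

Step 11 (the proposed new epoxidation: face selectivity, competing delivery from the C8 hydroxyl, transannular ether formation). The fallback uses known chemistry, sets out from 18 and epoxidises under reagent control before the ring is closed. Sharpless epoxidation (Ti(OiPr)4, D-(−)-diisopropyl tartrate, t-BuOOH, 4 Å molecular sieves, CH2Cl2, −20 °C) pairs the 13R carbinol with the D-tartrate, which is the fast, erythro-selective case of the Sharpless kinetic resolution. It gives (4S,5S)-4-{(2R)-2-hydroxy-2-[(2R,3S)-3-[(3S)-3-hydroxy-3-methylpent-4-en-1-yl]-2-methyloxiran-2-yl]ethyl}-3-methylidene-5-[(1E)-2-methylpenta-1,4-dien-1-yl]oxolan-2-one F5. Acetylation (Ac2O, pyridine, DMAP) gives (1R)-1-[(2S,3S)-3-[(3S)-3-hydroxy-3-methylpent-4-en-1-yl]-2-methyloxiran-2-yl]-2-[(2S,3S)-4-methylidene-2-[(1E)-2-methylpenta-1,4-dien-1-yl]-5-oxooxolan-3-yl]ethyl acetate F6. Ring-closing metathesis of F6 (second-generation Grubbs catalyst, benzoquinone, CH2Cl2, 1 mM, 40 °C) closes the macrocycle, and the route is rejoined at 21.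

**Further compounds**

F1 | step 7 | methyl 3-(acetyloxy)-5-[(tert-butyldimethylsilyl)oxy]-2-methylidenepentanoate | COC(=O)C(=C)C(OC(C)=O)CCO[Si](C)(C)C(C)(C)C
F2 | step 7 | methyl (2E)-5-[(tert-butyldimethylsilyl)oxy]-2-[(4,4,5,5-tetramethyl-1,3,2-dioxaborolan-2-yl)methyl]pent-2-enoate | COC(=O)/C(CB1OC(C)(C)C(C)(C)O1)=C/CCO[Si](C)(C)C(C)(C)C
F3 | step 7 | methyl (3S,4S,5E)-3-{2-[(tert-butyldimethylsilyl)oxy]ethyl}-4-hydroxy-6-methyl-2-methylidenenona-5,8-dienoate | COC(=O)C(=C)[C@H](CCO[Si](C)(C)C(C)(C)C)[C@@H](O)/C=C(\C)CC=C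
F4 | step 10 | 2-[(2S,3S)-2-[(1E,4E,6S,9Z)-6-hydroxy-10-iodo-2,6-dimethylundeca-1,4,9-trien-1-yl]-4-methylidene-5-oxooxolan-3-yl]acetaldehyde | O=CC[C@@H]1[C@H](/C=C(\C)C/C=C/[C@@](C)(O)CC/C=C(/C)I)OC(=O)C1=C
F5 | step 11 | (4S,5S)-4-{(2R)-2-hydroxy-2-[(2R,3S)-3-[(3S)-3-hydroxy-3-methylpent-4-en-1-yl]-2-methyloxiran-2-yl]ethyl}-3-methylidene-5-[(1E)-2-methylpenta-1,4-dien-1-yl]oxolan-2-one | C=C[C@@](C)(O)CC[C@@H]2O[C@]2(C)[C@H](O)C[C@@H]1[C@H](/C=C(\C)CC=C)OC(=O)C1=C
F6 | step 11 | (1R)-1-[(2S,3S)-3-[(3S)-3-hydroxy-3-methylpent-4-en-1-yl]-2-methyloxiran-2-yl]-2-[(2S,3S)-4-methylidene-2-[(1E)-2-methylpenta-1,4-dien-1-yl]-5-oxooxolan-3-yl]ethyl acetate | C=C[C@@](C)(O)CC[C@@H]2O[C@]2(C)[C@H](OC(C)=O)C[C@@H]1[C@H](/C=C(\C)CC=C)OC(=O)C1=C
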